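**Assumption:** lignan numbering is used (C7 = ArCH–O, C8 = CH–CH2OH, C8' = CH–CH2Ar', C9' = OCH2). The p‑quinone methide in step 11 is not isolated; its formation and ring closure count as one step.

## Retrosynthetic overview
1. The tetrahydrofuran (the only ring to build) is closed second to last by a 5‑exo intramolecular oxa‑Michael (1,6‑conjugate) addition of the C9'–OH onto a p‑quinone methide at C7; this sets C7 trans to C8.
2. The quinone methide comes from DDQ dehydrogenation of a (2R,3R)‑2,3‑dibenzylbutane‑1,4‑diol. The diol is C2‑symmetric apart from its phenol protecting groups, so the free phenol (ring A) decides which benzylic carbon is oxidised; either choice gives the same skeleton.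
3. The diol comes from LiAlH4 reduction of a trans‑dibenzyl‑5‑menthyloxybutyrolactone, which also removes the menthyl acetal and the ring‑A pivalate.
4. That lactone is assembled in one pot from three fragments: a lithiated aryl dithiane (ring B), (5R)‑5‑menthyloxyfuran‑2(5H)‑one (source of C8 and C8' chirality) and a benzyl bromide (ring A).
5. The three fragments come from syringaldehyde (twice) and from furfural plus (−)‑menthol.

## Route

### Branch 1: ring‑B dithiane

**Step 1**
Reactants: 1 syringaldehyde; 2 propane‑1,3‑dithiol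
Product: 3 4‑(1,3‑dithian‑2‑yl)‑2,6‑dimethoxyphenol
Conditions: BF3·OEt2 (cat.), CH2Cl2, 0 °C → rt
Reagents that add atoms: propane‑1,3‑dithiol, SCCCS
Why: Lewis‑acid dithioacetalisation of an aryl aldehyde; done before silylation so no protecting group is exposed to BF3/thiol.

**Step 2**
Reactants: 3; 4 triisopropylsilyl chloride
Product: 5 2‑[3,5‑dimethoxy‑4‑(triisopropylsilyloxy)phenyl]‑1,3‑dithiane
Conditions: TIPSCl, imidazole, DMAP (cat.), DMF, 40 °C
Reagents that add atoms: TIPSCl, CC(C)[Si](Cl)(C(C)C)C(C)C
Why: O‑silylation of the phenol; the aryl TIPS ether tolerates n‑BuLi, Raney Ni, LiAlH4 at 0 °C and DDQ, and is removed last with fluoride.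

### Branch 2: chiral butenolide

**Step 3**
Reactants: 6 furfural; 7 dioxygen
Product: 8 5‑hydroxyfuran‑2(5H)‑one (racemic)
Conditions: O2, hν (visible), rose bengal (cat.), MeOH, rt
Reagents that add atoms: O2, O=O
Why: singlet‑oxygen [4+2] photooxygenation of the furan; methanolysis of the endoperoxide expels the formyl carbon as methyl formate.

**Step 4**
Reactants: 8; 9 (−)‑menthol
Product: 10 (5R)‑5‑[(1R,2S,5R)‑menthyloxy]furan‑2(5H)‑one
Conditions: (−)‑menthol, CSA (cat.), toluene, 110 °C (−H2O); crystallise from petroleum ether, −20 °C; acid‑epimerise and recycle the mother liquor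
Reagents that add atoms: (−)‑menthol, CC(C)[C@@H]1CC[C@@H](C)C[C@H]1O
Why: acid‑catalysed acetalisation gives both C5 epimers, which interconvert under acid; the (5R) diastereomer crystallises selectively.

### Branch 3: ring‑A benzyl bromide

**Step 5**
Reactants: 1 syringaldehyde; 11 pivaloyl chloride
Product: 12 4‑formyl‑2,6‑dimethoxyphenyl pivalate
Conditions: PivCl, Et3N, DMAP (cat.), CH2Cl2, 0 °C → rt
Reagents that add atoms: PivCl, CC(C)(C)C(=O)Cl
Why: phenol acylation; the doubly ortho‑flanked pivalate resists enolate attack in step 8 and is cleaved for free by LiAlH4 in step 10.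

**Step 6**
Reactants: 12
Product: 13 4‑(hydroxymethyl)‑2,6‑dimethoxyphenyl pivalate
Conditions: NaBH4, THF–MeOH, 0 °C
Reagents that add atoms: none
Why: chemoselective borohydride reduction of the aldehyde; the hindered aryl pivalate is untouched at 0 °C.

**Step 7**
Reactants: 13; 14 phosphorus tribromide
Product: 15 4‑(bromomethyl)‑2,6‑dimethoxyphenyl pivalate
Conditions: PBr3, CH2Cl2, 0 °C
Reagents that add atoms: PBr3, BrP(Br)Br
Why: standard conversion of a benzylic alcohol to the bromide; the acyloxy arene keeps the bromide stable enough to handle.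

### Union and completion

**Step 8**
Reactants: 5; 10; 15
Product: 16 (3R,4R,5R)‑3‑[3,5‑dimethoxy‑4‑(pivaloyloxy)benzyl]‑4‑{2‑[3,5‑dimethoxy‑4‑(triisopropylsilyloxy)phenyl]‑1,3‑dithian‑2‑yl}‑5‑[(1R,2S,5R)‑menthyloxy]dihydrofuran‑2(3H)‑one
Conditions: 5, n‑BuLi, THF, −78 → −20 °C; then 10, −78 °C; then 15, HMPA (or DMPU), −78 °C → rt
Reagents that add atoms: none (all three reactants are incorporated)
Why: tandem Michael addition–enolate alkylation; the dithianyl anion adds to C4 anti to the C5 menthyloxy group (sets C8'), and the enolate is benzylated anti to the bulky dithianyl group (sets C8, trans).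

**Step 9**
Reactants: 16
Product: 17 (3R,4R,5R)‑3‑[3,5‑dimethoxy‑4‑(pivaloyloxy)benzyl]‑4‑[3,5‑dimethoxy‑4‑(triisopropylsilyloxy)benzyl]‑5‑[(1R,2S,5R)‑menthyloxy]dihydrofuran‑2(3H)‑one
Conditions: Raney Ni (W‑2), EtOH–THF, rt → 50 °C
Reagents that add atoms: none
Why: reductive desulfurisation turns the dithiane carbon into the C7' methylene; no stereocentre is involved and the ester, silyl ether, acetal and lactone are inert.

**Step 10**
Reactants: 17
Product: 18 (2R,3R)‑2‑(4‑hydroxy‑3,5‑dimethoxybenzyl)‑3‑[3,5‑dimethoxy‑4‑(triisopropylsilyloxy)benzyl]butane‑1,4‑diol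
Conditions: LiAlH4 (4 equiv), THF, 0 °C → rt; Rochelle salt work‑up (menthol recovered)
Reagents that add atoms: none
Why: hydride reduction opens the lactone, the resulting hemiacetal alkoxide loses menthoxide and the aldehyde is reduced, giving the 1,4‑diol; the pivalate is cleaved in the same pot to free only the ring‑A phenol; C8 and C8' are not epimerisable here.

**Step 11**
Reactants: 18
Product: 19 {(2S,3R,4R)‑2‑(4‑hydroxy‑3,5‑dimethoxyphenyl)‑4‑[3,5‑dimethoxy‑4‑(triisopropylsilyloxy)benzyl]tetrahydrofuran‑3‑yl}methanol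
Conditions: DDQ (1.0 equiv, slow addition), anhydrous CH2Cl2, 4 Å MS, 0 °C → rt
Reagents that add atoms: none
Why: DDQ dehydrogenates the free 4‑alkyl‑2,6‑dimethoxyphenol to the p‑quinone methide, and the C9'–OH closes the ring by 5‑exo‑trig intramolecular oxa‑Michael (1,6‑conjugate) addition; the aryl group ends up trans to the C8 CH2OH (7S) because the alternative is the all‑cis ring and the addition is reversible. The silylated ring B is oxidised much more slowly.

**Step 12**
Reactants: 19
Product: 20 (+)‑(7S,8R,8'R)‑5,5'‑dimethoxylariciresinol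
Conditions: TBAF, AcOH (1:1), THF, 0 °C
Reagents that add atoms: none
Why: fluoride cleavage of the aryl silyl ether; buffered, non‑acidic conditions avoid both C7 epimerisation and Friedel–Crafts closure to the aryltetralin.

## Compound list
1 | syringaldehyde | COc1cc(C=O)cc(OC)c1O | starting material
2 | propane‑1,3‑dithiol | SCCCS | starting material (reagent)
3 | 4‑(1,3‑dithian‑2‑yl)‑2,6‑dimethoxyphenol | COc1cc(C2SCCCS2)cc(OC)c1O | intermediate
4 | triisopropylsilyl chloride | CC(C)[Si](Cl)(C(C)C)C(C)C | starting material (reagent)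
5 | 2‑[3,5‑dimethoxy‑4‑(triisopropylsilyloxy)phenyl]‑1,3‑dithiane | COc1cc(C2SCCCS2)cc(OC)c1O[Si](C(C)C)(C(C)C)C(C)C | intermediate
6 | furfural | O=Cc1ccco1 | starting material
7 | dioxygen | O=O | starting material (reagent)
8 | 5‑hydroxyfuran‑2(5H)‑one (racemic) | OC1OC(=O)C=C1 | intermediate
9 | (−)‑menthol, (1R,2S,5R) | CC(C)[C@@H]1CC[C@@H](C)C[C@H]1O | starting material
10 | (5R)‑5‑[(1R,2S,5R)‑menthyloxy]furan‑2(5H)‑one | O=C1C=C[C@H](O[C@@H]2C[C@H](C)CC[C@H]2C(C)C)O1 | intermediate
11 | pivaloyl chloride | CC(C)(C)C(=O)Cl | starting material (reagent)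
12 | 4‑formyl‑2,6‑dimethoxyphenyl pivalate | COc1cc(C=O)cc(OC)c1OC(=O)C(C)(C)C | intermediate
13 | 4‑(hydroxymethyl)‑2,6‑dimethoxyphenyl pivalate | COc1cc(CO)cc(OC)c1OC(=O)C(C)(C)C | intermediate
14 | phosphorus tribromide | BrP(Br)Br | starting material (reagent)
15 | 4‑(bromomethyl)‑2,6‑dimethoxyphenyl pivalate | COc1cc(CBr)cc(OC)c1OC(=O)C(C)(C)C | intermediate
16 | (3R,4R,5R) dithianyl lactone (step 8 product) | O=C1[C@H](Cc2cc(OC)c(OC(=O)C(C)(C)C)c(OC)c2)[C@@H](C2(c3cc(OC)c(O[Si](C(C)C)(C(C)C)C(C)C)c(OC)c3)SCCCS2)[C@H](O[C@@H]2C[C@H](C)CC[C@H]2C(C)C)O1 | intermediate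
17 | (3R,4R,5R) trans‑dibenzyl‑5‑menthyloxy lactone | O=C1[C@H](Cc2cc(OC)c(OC(=O)C(C)(C)C)c(OC)c2)[C@@H](Cc2cc(OC)c(O[Si](C(C)C)(C(C)C)C(C)C)c(OC)c2)[C@H](O[C@@H]2C[C@H](C)CC[C@H]2C(C)C)O1 | intermediate
18 | (2R,3R)‑2‑(4‑hydroxy‑3,5‑dimethoxybenzyl)‑3‑[3,5‑dimethoxy‑4‑(triisopropylsilyloxy)benzyl]butane‑1,4‑diol | OC[C@H](Cc1cc(OC)c(O)c(OC)c1)[C@@H](Cc1cc(OC)c(O[Si](C(C)C)(C(C)C)C(C)C)c(OC)c1)CO | intermediate
19 | 4'‑O‑TIPS‑(7S,8R,8'R)‑5,5'‑dimethoxylariciresinol | COc1cc(C[C@H]2CO[C@H](c3cc(OC)c(O)c(OC)c3)[C@H]2CO)cc(OC)c1O[Si](C(C)C)(C(C)C)C(C)C | intermediate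
20 | (+)‑(7S,8R,8'R)‑5,5'‑dimethoxylariciresinol | COc1cc(C[C@H]2CO[C@H](c3cc(OC)c(O)c(OC)c3)[C@H]2CO)cc(OC)c1O | target

## Summary
Total step count: 12.
Longest linear sequence: 8 steps (steps 5, 6, 7, 8, 9, 10, 11, 12), which is two thirds of the total.

Three steps most likely to fail:

1. **Step 8 (three‑component addition–alkylation).** The hindered enolate may be trapped poorly, or may attack the pivalate. Fallback: form the two C–C bonds separately. Make (R)‑β‑(4‑benzyloxy‑3,5‑dimethoxybenzyl)‑γ‑butyrolactone by Stobbe condensation of O‑benzylsyringaldehyde with dimethyl succinate, Rh‑catalysed asymmetric hydrogenation and Ca(BH4)2 reduction/lactonisation. Then alkylate its LiHMDS enolate with bromide 15 (trans‑selective) and rejoin the route at the LiAlH4 step, ending with hydrogenolysis of the benzyl ether instead of fluoride.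

2. **Step 11 (DDQ quinone methide formation and ring closure).** Risks are over‑oxidation at C7 of the product and C‑attack by ring B to give the aryltetralin. Fallback: bring C7 in already oxygenated. Quench the step‑8 enolate with an O‑protected syringaldehyde (aldol instead of alkylation) and carry the benzylic alcohol through desulfurisation and reduction. Generate the quinone methide without oxidant from the p‑hydroxybenzyl alcohol (phenol unmasking, mild ionisation); both carbinol epimers converge on the 7,8‑trans ring.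

3. **Step 10 (LiAlH4 global reduction).** The aryl TIPS ether may be partly lost, which removes the differentiation of the two phenols, or the acetal may reduce incompletely. Fallback: change the protecting‑group logic and sequence. Carry ring B as a benzyl ether. First convert 17 to the menthol‑free trans‑dibenzylbutyrolactone (NaBH4/aq. KOH, then acid), purify it, and reduce with LiBH4. After the ring closure, finish by hydrogenolysis.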